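**Plan**

- Cuts: C7=C8 and C7'=C8' release crocetin dialdehyde (C20) from a ring-end C15 sulfone and an acyclic-end C15 phosphonium salt. In the ring end the cuts are C1''–C2'' (sp3–sp2 coupling), the temporary bond C1''=C7, and the ring bonds C2–C3 and C5–C6.
- Enabling feature: ring carbons C2 and C6 hold their exocyclic carbons C1'' and C7 cis across the gem-dimethyl carbon C1. Ring C1–C6 can therefore be made as a bicyclo[3.2.1]oct-6-en-3-one with C1 as the one-carbon bridge and C1''=C7 as the etheno bridge.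
- Ring end, forward: 5,5-dimethylcyclopentadiene plus an oxyallyl cation closes the only ring by (4+3) cycloaddition. Then α-methylation, enol triflate, ozonolytic opening of the bridge, triflate reduction (C4=C5), iodoetherification to tell the two arms apart, Negishi coupling for the side chain, and a sulfone at C7.
- Acyclic end, forward: (R)-lavandulol is hydrated, oxidised and extended by a C5 phosphonate to the phosphonium salt. Wittig reaction with crocetin dialdehyde, Julia–Kocienski union with the ring sulfone and desilylation finish the chain.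
- Stereochemistry: the C2/C6 cis relation comes from the bicyclic cycloadduct, the absolute sense (2R,6R) from enantiotopic deprotonation of the meso ketone by a chiral lithium amide, and C2' (S) from the chiral pool. Alkene geometry comes from syn-carboalumination, Horner–Wadsworth–Emmons and Julia–Kocienski olefination, and thermal equilibration.

Key step: step 3

Locants C1–C15, C1''–C4'' and C1'–C15' are those of the target (carotenoid numbering).

Assumption: (R)-(−)-lavandulol and crocetin dialdehyde (8,8'-diapocarotene-8,8'-dial) are taken as purchasable.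

Assumption: the (R,R)-amide is written in step 4; which antipode removes the required proton has to be confirmed on the first run, and the mirror-image amide is used if the sense is opposite.

Assumption: the new methyl group of step 4 is drawn on the etheno-bridge face, away from the syn-8-methyl group; this carbon becomes sp2 in step 5, so the other epimer serves equally.

Remark: C2' is S in the target although (R)-lavandulol is used, because the CIP ranking of the substituents changes while the spatial arrangement does not.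

**Route**

Step 1
Reactants: 1 4,4-dimethylcyclopent-2-en-1-one
Product: 2 4,4-dimethylcyclopent-2-en-1-one p-toluenesulfonylhydrazone
Conditions: TsNHNH2, MeOH, cat. HCl, 25 °C
Reagents that add atoms: p-toluenesulfonyl hydrazide, Cc1ccc(cc1)S(=O)(=O)NN
Why: Hydrazone condensation at the carbonyl group should prevail because conjugate addition is hindered by the quaternary carbon next to the β-position.

Step 2
Reactants: 2 4,4-dimethylcyclopent-2-en-1-one p-toluenesulfonylhydrazone
Product: 4 5,5-dimethylcyclopenta-1,3-diene, via vinyllithium 3 (not isolated)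
Conditions: MeLi (2.2 equiv), Et2O, 0 → 25 °C; then H2O, 0 °C
Reagents that add atoms: none
Why: Shapiro reaction: the dianion formed by deprotonation at the α'-methylene loses sulfinate and N2 to give vinyllithium 3, whose protonation should give the volatile diene, which cannot isomerise by 1,5-hydrogen shift.

Step 3
Reactants: 4 5,5-dimethylcyclopenta-1,3-diene; 5 1,1,3,3-tetrabromoacetone
Product: 7 meso-8,8-dimethylbicyclo[3.2.1]oct-6-en-3-one, via dibromo cycloadduct 6 (not isolated)
Conditions: Zn–Cu couple, DME, −10 → 25 °C (slow addition of 5); then Zn–Cu couple, NH4Cl, MeOH, 25 °C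
Reagents that add atoms: none
Why: Two-electron reduction of 5 by zinc gives a zinc enolate that ionises bromide to the 1,3-dibromo-2-oxyallyl cation, a three-carbon 2π partner that should add across the termini of the s-cis-locked diene 4 in a concerted or rapidly stepwise (4+3) cycloaddition; the closest known reaction type is the cycloaddition of polybromoketone-derived oxyallyl cations with cyclopentadiene or furan followed by zinc debromination. The six-membered ring C1–C6 closes by cycloaddition, both new sigma bonds (C2–C3 and C5–C6) forming at the diene termini, so the former cyclopentene survives as the etheno bridge C1''=C7 and the CMe2 carbon becomes the one-carbon bridge C1. The two bridgehead stereocentres are set cis by suprafacial addition to the cyclic diene, that is, by the bicyclic topology itself; the product is meso and the bromine-bearing centres of 6 are erased by the reductive work-up. No regio- or facial selectivity is needed because both partners are symmetric and the two faces of 4 are equivalent. The selectivity the step does need is capture of the cation by the diene in preference to its further reduction, which slow addition of 5 to diene and couple should secure.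

Step 4
Reactants: 7 meso-8,8-dimethylbicyclo[3.2.1]oct-6-en-3-one
Product: 8 (1R,2S,5R)-2,8,8-trimethylbicyclo[3.2.1]oct-6-en-3-one
Conditions: (R,R)-bis(1-phenylethyl)amine·HCl, n-BuLi (2 equiv), THF, −78 °C; then 7; then MeI, −78 → −40 °C
Reagents that add atoms: iodomethane, CI
Why: Enantioselective deprotonation of a meso ketone by a C2-symmetric chiral lithium amide (with LiCl formed in situ) followed by enolate C-methylation: the base chooses one of the two enantiotopic α-methylenes and so fixes which bridgehead becomes C6, and the methyl should enter anti to the syn-8-methyl group.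

Step 5
Reactants: 8 (1R,2S,5R)-2,8,8-trimethylbicyclo[3.2.1]oct-6-en-3-one
Product: 10 (1S,5R)-2,8,8-trimethylbicyclo[3.2.1]octa-2,6-dien-3-yl trifluoromethanesulfonate, via trimethylsilyl enol ether 9 (not isolated)
Conditions: Me3SiI, HN(SiMe3)2, CH2Cl2, −20 → 25 °C; then CsF, PhNTf2, DME, 25 °C
Reagents that add atoms: N-phenylbis(trifluoromethanesulfonimide), O=S(=O)(N(c1ccccc1)S(=O)(=O)C(F)(F)F)C(F)(F)F
Why: Thermodynamic silyl enol ether formation places the enol double bond toward the methyl-bearing carbon, and fluoride-triggered O-triflation should transfer that regiochemistry to the enol triflate while the methyl-bearing stereocentre becomes sp2.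

Step 6
Reactants: 10 (1S,5R)-2,8,8-trimethylbicyclo[3.2.1]octa-2,6-dien-3-yl trifluoromethanesulfonate
Product: 12 cis-3,5-bis(hydroxymethyl)-2,4,4-trimethylcyclohex-1-en-1-yl trifluoromethanesulfonate, via ozonide 11 (not isolated)
Conditions: O3 (1 equiv, Sudan Red 7B end point), CH2Cl2, −78 °C; then NaBH4, MeOH, −78 → 0 °C
Reagents that add atoms: ozone, [O-][O+]=O
Why: Chemoselective ozonolysis with reductive work-up: the strained cis-disubstituted bridge alkene should react far faster with electrophilic ozone than the tetrasubstituted, triflate-deactivated enol double bond, and cleavage frees the two hydroxymethyl arms in the cis relation fixed in step 3.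

Step 7
Reactants: 12 cis-3,5-bis(hydroxymethyl)-2,4,4-trimethylcyclohex-1-en-1-yl trifluoromethanesulfonate
Product: 13 [(1R,5S)-2,6,6-trimethylcyclohex-2-ene-1,5-diyl]dimethanol
Conditions: Pd(OAc)2 (5 mol %), PPh3 (10 mol %), HCO2H, Et3N, DMF, 60 °C
Reagents that add atoms: none
Why: Palladium-catalysed formate reduction of an enol triflate (oxidative addition, formate exchange, decarboxylation, C–H reductive elimination) should give the C4=C5 alkene in place without affecting the free hydroxyl groups.

Step 8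
Reactants: 13 [(1R,5S)-2,6,6-trimethylcyclohex-2-ene-1,5-diyl]dimethanol
Product: 14 (7-iodo-1,5,5-trimethyl-2-oxabicyclo[2.2.2]octan-6-yl)methanol with iodine anti to the ring oxygen
Conditions: I2, NaHCO3, MeCN, 0 °C
Reagents that add atoms: iodine, II
Why: Iodoetherification: only the hydroxymethyl group on C2 is 1,4-related to the tertiary alkene carbon C5 and can close a cineole-type ether, whereas the arm on C6 could only form an oxetane or a 5-endo ether, so the two arms are told apart; oxygen adds on the arm face and iodine anti, both new centres being temporary.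

Step 9
Reactants: 14 (7-iodo-1,5,5-trimethyl-2-oxabicyclo[2.2.2]octan-6-yl)methanol
Product: 15 tert-butyldimethylsilyl ether of 14
Conditions: t-BuMe2SiCl, imidazole, DMF, 25 °C
Reagents that add atoms: tert-butyl(chloro)dimethylsilane, CC(C)(C)[Si](C)(C)Cl
Why: Standard silylation of the only free (primary) hydroxyl group, the one on C7.

Step 10
Reactants: 15 tert-butyldimethylsilyl ether of 14
Product: 16 [cis-5-({[tert-butyl(dimethyl)silyl]oxy}methyl)-4,6,6-trimethylcyclohex-3-en-1-yl]methanol
Conditions: Zn dust, AcOH, EtOH, 25 °C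
Reagents that add atoms: none
Why: Zinc-mediated reductive β-elimination of the anti-periplanar β-iodo ether should regenerate the C4=C5 double bond exactly where it was and release the C1'' hydroxyl group.

Step 11
Reactants: 16 [cis-5-({[tert-butyl(dimethyl)silyl]oxy}methyl)-4,6,6-trimethylcyclohex-3-en-1-yl]methanol
Product: 17 tert-butyl{[cis-5-(iodomethyl)-2,6,6-trimethylcyclohex-2-en-1-yl]methoxy}dimethylsilane
Conditions: PPh3, I2, imidazole, CH2Cl2, 0 °C (reagent preformed); then 16, 0 → 25 °C
Reagents that add atoms: iodine, II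
Why: Appel-type iodination: SN2 displacement of the alkoxyphosphonium ion by iodide, with the reagent preformed so that no free iodine meets the alkene.

Step 12
Reactants: 18 prop-2-yn-1-ol
Product: 20 (E)-3-iodo-2-methylprop-2-en-1-ol, via alkenylalane 19 (not isolated)
Conditions: Me3Al (3 equiv), Cp2ZrCl2 (25 mol %), CH2Cl2, 0 → 25 °C; then I2, THF, −30 → 0 °C
Reagents that add atoms: trimethylaluminium, C[Al](C)C; iodine, II
Why: Zirconium-catalysed carboalumination (Negishi carboalumination) adds methyl and aluminium syn across the alkyne, and iodinolysis of the alkenyl–aluminium bond with retention should give the E-iodide.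

Step 13
Reactants: 20 (E)-3-iodo-2-methylprop-2-en-1-ol
Product: 21 tert-butyl{[(E)-3-iodo-2-methylprop-2-en-1-yl]oxy}diphenylsilane
Conditions: t-BuPh2SiCl, imidazole, CH2Cl2, 25 °C
Reagents that add atoms: tert-butyl(chloro)diphenylsilane, CC(C)(C)[Si](Cl)(c1ccccc1)c1ccccc1
Why: Standard silylation of a primary allylic alcohol with a group that outlasts the later acidic removal of the other silyl ether.

Step 14
Reactants: 17 tert-butyl{[cis-5-(iodomethyl)-2,6,6-trimethylcyclohex-2-en-1-yl]methoxy}dimethylsilane; 21 tert-butyl{[(E)-3-iodo-2-methylprop-2-en-1-yl]oxy}diphenylsilane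
Product: 23 tert-butyl{[cis-5-{(E)-4-[(tert-butyldiphenylsilyl)oxy]-3-methylbut-2-en-1-yl}-2,6,6-trimethylcyclohex-2-en-1-yl]methoxy}dimethylsilane, via alkylzinc iodide 22 (not isolated)
Conditions: Zn dust (activated with BrCH2CH2Br and Me3SiCl), LiCl, THF, 40 °C; then 21, Pd(PPh3)4 (5 mol %), 25 → 50 °C
Reagents that add atoms: none
Why: Negishi sp3–sp2 cross-coupling: LiCl-assisted zinc insertion into the primary C–I bond and palladium-catalysed coupling with the alkenyl iodide should form C1''–C2'' with retention of the E geometry.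

Step 15
Reactants: 23 the bis(silyl ether) of step 14
Product: 24 [cis-5-{(E)-4-[(tert-butyldiphenylsilyl)oxy]-3-methylbut-2-en-1-yl}-2,6,6-trimethylcyclohex-2-en-1-yl]methanol
Conditions: camphorsulfonic acid (10 mol %), MeOH/CH2Cl2, 0 → 25 °C
Reagents that add atoms: none
Why: Acid-catalysed methanolysis of silyl ethers, in which the primary tert-butyldimethylsilyl ether is cleaved much faster than the bulkier tert-butyldiphenylsilyl ether.

Step 16
Reactants: 24 the C7 alcohol of step 15
Product: 25 5-{[cis-5-{(E)-4-[(tert-butyldiphenylsilyl)oxy]-3-methylbut-2-en-1-yl}-2,6,6-trimethylcyclohex-2-en-1-yl]methylsulfanyl}-1-phenyl-1H-tetrazole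
Conditions: 1-phenyl-1H-tetrazole-5-thiol, PPh3, i-PrO2CN=NCO2i-Pr, THF, 0 → 25 °C
Reagents that add atoms: 1-phenyl-1H-tetrazole-5-thiol, Sc1nnnn1-c1ccccc1
Why: Mitsunobu thioetherification of a primary alcohol with an acidic heteroaryl thiol; the stereocentre at C6 is not involved.

Step 17
Reactants: 25 the tetrazolyl sulfide of step 16
Product: 26 5-{[cis-5-{(E)-4-[(tert-butyldiphenylsilyl)oxy]-3-methylbut-2-en-1-yl}-2,6,6-trimethylcyclohex-2-en-1-yl]methylsulfonyl}-1-phenyl-1H-tetrazole
Conditions: (NH4)6Mo7O24·4H2O (10 mol %), 30% H2O2, EtOH, 0 → 25 °C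
Reagents that add atoms: hydrogen peroxide, OO
Why: Molybdate-catalysed sulfide-to-sulfone oxidation, in which the peroxo-molybdenum species should oxidise sulfur much faster than it epoxidises the two trisubstituted alkenes.

Step 18
Reactants: 27 (R)-lavandulol
Product: 28 triethyl{[(2R)-5-methyl-2-(prop-1-en-2-yl)hex-4-en-1-yl]oxy}silane
Conditions: Et3SiCl, imidazole, CH2Cl2, 0 °C
Reagents that add atoms: chlorotriethylsilane, CC[Si](Cl)(CC)CC
Why: Silylation of the primary alcohol, so that the oxygen cannot capture a mercurinium ion on the prenyl double bond in the next step.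

Step 19
Reactants: 28 triethyl{[(2R)-5-methyl-2-(prop-1-en-2-yl)hex-4-en-1-yl]oxy}silane
Product: 30 (3S)-2,6-dimethyl-3-[(triethylsilyloxy)methyl]hept-5-en-2-ol, via acetoxymercurio alcohol 29 (not isolated)
Conditions: Hg(OAc)2 (1.0 equiv), THF/H2O (1:1), 0 °C; then NaOH, NaBH4, 0 °C
Reagents that add atoms: water, O
Why: Oxymercuration–demercuration (Markovnikov hydration), in which the 1,1-disubstituted alkene should be mercurated much faster than the trisubstituted prenyl double bond; the existing stereocentre is untouched and no new one remains in the product.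

Step 20
Reactants: 30 (3S)-2,6-dimethyl-3-[(triethylsilyloxy)methyl]hept-5-en-2-ol
Product: 31 triethyl{[(3S)-2,6-dimethyl-3-[(triethylsilyloxy)methyl]hept-5-en-2-yl]oxy}silane
Conditions: Et3SiOTf, 2,6-lutidine, CH2Cl2, −78 → 0 °C
Reagents that add atoms: triethylsilyl trifluoromethanesulfonate, CC[Si](CC)(CC)OS(=O)(=O)C(F)(F)F
Why: Silylation of a tertiary alcohol with a silyl triflate; any diol formed by loss of the primary silyl group in step 19 converges on the same bis(silyl ether).

Step 21
Reactants: 31 triethyl{[(3S)-2,6-dimethyl-3-[(triethylsilyloxy)methyl]hept-5-en-2-yl]oxy}silane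
Product: 32 (2R)-5-methyl-2-[2-(triethylsilyloxy)propan-2-yl]hex-4-enal
Conditions: (COCl)2, DMSO, CH2Cl2, −78 → −30 °C; then Et3N, −78 → 0 °C
Reagents that add atoms: none
Why: Swern oxidation applied directly to a primary triethylsilyl ether: the chlorosulfonium salt cleaves the primary Si–O bond to the alkoxysulfonium ion while the tertiary silyl ether is inert, and the low temperature should preserve the α-stereocentre.

Step 22
Reactants: 32 (2R)-5-methyl-2-[2-(triethylsilyloxy)propan-2-yl]hex-4-enal; 33 triethyl 3-methyl-4-phosphonocrotonate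
Product: 34 ethyl (2E,4E,6S)-3,9-dimethyl-6-[2-(triethylsilyloxy)propan-2-yl]deca-2,4,8-trienoate
Conditions: 33, LiN(SiMe3)2, THF, −78 °C; then 32, −78 → 0 °C
Reagents that add atoms: none
Why: Horner–Wadsworth–Emmons olefination with a vinylogous phosphonate should form the C3'=C4' bond E, and any 2Z isomer from the reagent is removed by chromatography.

Step 23
Reactants: 34 ethyl (2E,4E,6S)-3,9-dimethyl-6-[2-(triethylsilyloxy)propan-2-yl]deca-2,4,8-trienoate
Product: 35 (2E,4E,6S)-3,9-dimethyl-6-[2-(triethylsilyloxy)propan-2-yl]deca-2,4,8-trien-1-ol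
Conditions: i-Bu2AlH (2.5 equiv), CH2Cl2, −78 °C; aq. KNaC4H4O6 (potassium sodium tartrate)
Reagents that add atoms: none
Why: 1,2-Reduction of a conjugated ester to the allylic alcohol by the aluminium hydride.

Step 24
Reactants: 35 (2E,4E,6S)-3,9-dimethyl-6-[2-(triethylsilyloxy)propan-2-yl]deca-2,4,8-trien-1-ol
Product: 37 [(2E,4E,6S)-3,9-dimethyl-6-[2-(triethylsilyloxy)propan-2-yl]deca-2,4,8-trien-1-yl]triphenylphosphonium bromide, via allylic bromide 36 (not isolated)
Conditions: CBr4, PPh3, CH2Cl2, −20 °C; then PPh3, 25 °C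
Reagents that add atoms: carbon tetrabromide, BrC(Br)(Br)Br; triphenylphosphine, c1ccc(cc1)P(c1ccccc1)c1ccccc1
Why: Appel bromination under neutral conditions (the tertiary silyl ether survives) followed by SN2 quaternisation of the allylic bromide with triphenylphosphine.

Step 25
Reactants: 37 the phosphonium bromide of step 24; 38 crocetin dialdehyde
Product: 39 (2'S,all-E)-2'-(3-methylbut-2-enyl)-1'-(triethylsilyloxy)-3',4'-didehydro-1',2'-dihydro-8-apo-ψ-caroten-8-al
Conditions: 38 (3 equiv), NaOMe, CH2Cl2/MeOH, 0 → 25 °C; then heptane, 80 °C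
Reagents that add atoms: none
Why: Wittig olefination of a semi-stabilised allylic ylide with excess dialdehyde should give the mono-adduct, and heating equilibrates the new C7'=C8' bond to E.

Step 26
Reactants: 26 the tetrazolyl sulfone of step 17; 39 the C35 aldehyde of step 25
Product: 40 the target with O–C4'' as tert-butyldiphenylsilyl ether and O–C1' as triethylsilyl ether
Conditions: 26, KN(SiMe3)2, THF, −78 °C; then 39, −78 → 25 °C
Reagents that add atoms: none
Why: Julia–Kocienski olefination: the metallated tetrazolyl sulfone adds to the aldehyde, and Smiles rearrangement with loss of SO2 and tetrazololate should give the E C7=C8 bond, leaving C6 (not acidic under these conditions) untouched.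

Step 27
Reactants: 40 the bis(silyl ether) of step 26
Product: 41 (2R,6R,2'S)-2-[(E)-4-hydroxy-3-methylbut-2-enyl]-2'-(3-methylbut-2-enyl)-3',4'-didehydro-1',2'-dihydro-ε,ψ-caroten-1'-ol
Conditions: Bu4NF, THF, 25 °C
Reagents that add atoms: none
Why: Fluoride-mediated cleavage of both silyl ethers, conditions that the polyene and the stereocentres should tolerate.

**Compound list**

1 | 4,4-dimethylcyclopent-2-en-1-one | CC1(C)CC(=O)C=C1 | starting material
2 | 4,4-dimethylcyclopent-2-en-1-one p-toluenesulfonylhydrazone | CC1(C)CC(=NNS(=O)(=O)c2ccc(C)cc2)C=C1 | intermediate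
3 | (5,5-dimethylcyclopenta-1,3-dien-2-yl)lithium | [Li]C1=CC(C)(C)C=C1 | intermediate (not isolated)
4 | 5,5-dimethylcyclopenta-1,3-diene | CC1(C)C=CC=C1 | intermediate
5 | 1,1,3,3-tetrabromoacetone | O=C(C(Br)Br)C(Br)Br | starting material
6 | 2,4-dibromo-8,8-dimethylbicyclo[3.2.1]oct-6-en-3-one (C–Br epimers) | O=C1C(Br)[C@H]2C=C[C@@H](C1Br)C2(C)C | intermediate (not isolated)
7 | meso-8,8-dimethylbicyclo[3.2.1]oct-6-en-3-one | O=C1C[C@H]2C=C[C@@H](C1)C2(C)C | intermediate
8 | (1R,2S,5R)-2,8,8-trimethylbicyclo[3.2.1]oct-6-en-3-one | C[C@@H]1C(=O)C[C@@H]2C=C[C@H]1C2(C)C | intermediate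
9 | (1S,5R)-2,8,8-trimethyl-3-(trimethylsilyloxy)bicyclo[3.2.1]octa-2,6-diene | CC1=C(O[Si](C)(C)C)C[C@@H]2C=C[C@H]1C2(C)C | intermediate (not isolated)
10 | (1S,5R)-2,8,8-trimethylbicyclo[3.2.1]octa-2,6-dien-3-yl trifluoromethanesulfonate | CC1=C(OS(=O)(=O)C(F)(F)F)C[C@@H]2C=C[C@H]1C2(C)C | intermediate
11 | ozonide (1,2,4-trioxolane) of 10 at the bridge alkene | CC1=C(OS(=O)(=O)C(F)(F)F)C[C@@H]2C3OOC(O3)[C@H]1C2(C)C | intermediate (not isolated)
12 | cis-3,5-bis(hydroxymethyl)-2,4,4-trimethylcyclohex-1-en-1-yl trifluoromethanesulfonate | OC[C@@H]1C(C)=C(OS(=O)(=O)C(F)(F)F)C[C@H](CO)C1(C)C | intermediate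
13 | [(1R,5S)-2,6,6-trimethylcyclohex-2-ene-1,5-diyl]dimethanol | OC[C@@H]1C(C)=CC[C@H](CO)C1(C)C | intermediate
14 | (7-iodo-1,5,5-trimethyl-2-oxabicyclo[2.2.2]octan-6-yl)methanol, iodine anti to the ring oxygen | OC[C@@H]1[C@]2(C)OC[C@@H](C[C@@H]2I)C1(C)C | intermediate
15 | tert-butyldimethylsilyl ether of 14 | CC(C)(C)[Si](C)(C)OC[C@@H]1[C@]2(C)OC[C@@H](C[C@@H]2I)C1(C)C | intermediate
16 | [cis-5-({[tert-butyl(dimethyl)silyl]oxy}methyl)-4,6,6-trimethylcyclohex-3-en-1-yl]methanol | CC(C)(C)[Si](C)(C)OC[C@@H]1C(C)=CC[C@H](CO)C1(C)C | intermediate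
17 | tert-butyl{[cis-5-(iodomethyl)-2,6,6-trimethylcyclohex-2-en-1-yl]methoxy}dimethylsilane | CC(C)(C)[Si](C)(C)OC[C@@H]1C(C)=CC[C@H](CI)C1(C)C | intermediate
18 | prop-2-yn-1-ol | C#CCO | starting material
19 | dimethyl[(E)-3-(dimethylalumanyloxy)-2-methylprop-1-enyl]alumane | C[Al](C)/C=C(\C)CO[Al](C)C | intermediate (not isolated)
20 | (E)-3-iodo-2-methylprop-2-en-1-ol | I/C=C(\C)CO | intermediate
21 | tert-butyl{[(E)-3-iodo-2-methylprop-2-en-1-yl]oxy}diphenylsilane | I/C=C(\C)CO[Si](c1ccccc1)(c1ccccc1)C(C)(C)C | intermediate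
22 | alkylzinc iodide from 17 (ring–CH2–ZnI at C1'') | CC(C)(C)[Si](C)(C)OC[C@@H]1C(C)=CC[C@H](C[Zn]I)C1(C)C | intermediate (not isolated)
23 | tert-butyl{[cis-5-{(E)-4-[(tert-butyldiphenylsilyl)oxy]-3-methylbut-2-en-1-yl}-2,6,6-trimethylcyclohex-2-en-1-yl]methoxy}dimethylsilane | CC(C)(C)[Si](C)(C)OC[C@@H]1C(C)=CC[C@H](C/C=C(\C)CO[Si](c2ccccc2)(c2ccccc2)C(C)(C)C)C1(C)C | intermediate
24 | [cis-5-{(E)-4-[(tert-butyldiphenylsilyl)oxy]-3-methylbut-2-en-1-yl}-2,6,6-trimethylcyclohex-2-en-1-yl]methanol | OC[C@@H]1C(C)=CC[C@H](C/C=C(\C)CO[Si](c2ccccc2)(c2ccccc2)C(C)(C)C)C1(C)C | intermediate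
25 | 5-{[cis-5-{(E)-4-[(tert-butyldiphenylsilyl)oxy]-3-methylbut-2-en-1-yl}-2,6,6-trimethylcyclohex-2-en-1-yl]methylsulfanyl}-1-phenyl-1H-tetrazole | C(Sc1nnnn1-c1ccccc1)[C@@H]1C(C)=CC[C@H](C/C=C(\C)CO[Si](c2ccccc2)(c2ccccc2)C(C)(C)C)C1(C)C | intermediate
26 | 5-{[cis-5-{(E)-4-[(tert-butyldiphenylsilyl)oxy]-3-methylbut-2-en-1-yl}-2,6,6-trimethylcyclohex-2-en-1-yl]methylsulfonyl}-1-phenyl-1H-tetrazole | C(S(=O)(=O)c1nnnn1-c1ccccc1)[C@@H]1C(C)=CC[C@H](C/C=C(\C)CO[Si](c2ccccc2)(c2ccccc2)C(C)(C)C)C1(C)C | intermediate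
27 | (R)-lavandulol, (2R)-5-methyl-2-(prop-1-en-2-yl)hex-4-en-1-ol | CC(C)=CC[C@@H](CO)C(C)=C | starting material
28 | triethyl{[(2R)-5-methyl-2-(prop-1-en-2-yl)hex-4-en-1-yl]oxy}silane | CC(C)=CC[C@@H](CO[Si](CC)(CC)CC)C(C)=C | intermediate
29 | acetoxymercurio alcohol from 28 (HgOAc on the former =CH2 carbon, epimers at the carbinol carbon) | CC(C)=CC[C@@H](CO[Si](CC)(CC)CC)C(C)(O)C[Hg]OC(C)=O | intermediate (not isolated)
30 | (3S)-2,6-dimethyl-3-[(triethylsilyloxy)methyl]hept-5-en-2-ol | CC(C)=CC[C@@H](CO[Si](CC)(CC)CC)C(C)(C)O | intermediate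
31 | triethyl{[(3S)-2,6-dimethyl-3-[(triethylsilyloxy)methyl]hept-5-en-2-yl]oxy}silane | CC(C)=CC[C@@H](CO[Si](CC)(CC)CC)C(C)(C)O[Si](CC)(CC)CC | intermediate
32 | (2R)-5-methyl-2-[2-(triethylsilyloxy)propan-2-yl]hex-4-enal | CC(C)=CC[C@@H](C=O)C(C)(C)O[Si](CC)(CC)CC | intermediate
33 | triethyl 3-methyl-4-phosphonocrotonate (ethyl 4-(diethoxyphosphoryl)-3-methylbut-2-enoate, E/Z mixture) | CCOC(=O)C=C(C)CP(=O)(OCC)OCC | starting material
34 | ethyl (2E,4E,6S)-3,9-dimethyl-6-[2-(triethylsilyloxy)propan-2-yl]deca-2,4,8-trienoate | CC(C)=CC[C@@H](/C=C/C(C)=C/C(=O)OCC)C(C)(C)O[Si](CC)(CC)CC | intermediate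
35 | (2E,4E,6S)-3,9-dimethyl-6-[2-(triethylsilyloxy)propan-2-yl]deca-2,4,8-trien-1-ol | CC(C)=CC[C@@H](/C=C/C(C)=C/CO)C(C)(C)O[Si](CC)(CC)CC | intermediate
36 | (2E,4E,6S)-1-bromo-3,9-dimethyl-6-[2-(triethylsilyloxy)propan-2-yl]deca-2,4,8-triene | CC(C)=CC[C@@H](/C=C/C(C)=C/CBr)C(C)(C)O[Si](CC)(CC)CC | intermediate (not isolated)
37 | [(2E,4E,6S)-3,9-dimethyl-6-[2-(triethylsilyloxy)propan-2-yl]deca-2,4,8-trien-1-yl]triphenylphosphonium bromide | CC(C)=CC[C@@H](/C=C/C(C)=C/C[P+](c1ccccc1)(c1ccccc1)c1ccccc1)C(C)(C)O[Si](CC)(CC)CC.[Br-] | intermediate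
38 | crocetin dialdehyde, (all-E)-2,6,11,15-tetramethylhexadeca-2,4,6,8,10,12,14-heptaenedial | O=C/C(C)=C/C=C/C(C)=C/C=C/C=C(C)/C=C/C=C(C)/C=O | starting material
39 | (2'S,all-E)-2'-(3-methylbut-2-enyl)-1'-(triethylsilyloxy)-3',4'-didehydro-1',2'-dihydro-8-apo-ψ-caroten-8-al | CC(C)=CC[C@@H](/C=C/C(C)=C/C=C/C(C)=C/C=C/C(C)=C/C=C/C=C(C)/C=C/C=C(C)/C=O)C(C)(C)O[Si](CC)(CC)CC | intermediate
40 | target with O–C4'' as tert-butyldiphenylsilyl ether and O–C1' as triethylsilyl ether | CC(C)=CC[C@@H](/C=C/C(C)=C/C=C/C(C)=C/C=C/C(C)=C/C=C/C=C(C)/C=C/C=C(C)/C=C/[C@@H]1C(C)=CC[C@H](C/C=C(\C)CO[Si](c2ccccc2)(c2ccccc2)C(C)(C)C)C1(C)C)C(C)(C)O[Si](CC)(CC)CC | intermediate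
41 | (2R,6R,2'S)-2-[(E)-4-hydroxy-3-methylbut-2-enyl]-2'-(3-methylbut-2-enyl)-3',4'-didehydro-1',2'-dihydro-ε,ψ-caroten-1'-ol (CNP0409952.1) | CC(C)=CC[C@@H](/C=C/C(C)=C/C=C/C(C)=C/C=C/C(C)=C/C=C/C=C(C)/C=C/C=C(C)/C=C/[C@@H]1C(C)=CC[C@H](C/C=C(\C)CO)C1(C)C)C(C)(C)O | target

**Step count and risks**

Total: 27 steps. Longest linear sequence: 17 steps (steps 1–11, 14–17, 26, 27). The alkenyl iodide branch has 2 steps (12, 13) and the acyclic-end branch has 8 (18–25).

The three steps most likely to fail:

Step 3. The gem-dimethyl carbon shields both faces of the diene termini, so the transient oxyallyl cation may be reduced further or oligomerise faster than it is captured, and the volatile diene may be lost. The fallback sets out from 4 and returns at 7. The cation is generated without a reducing metal, by base-induced ionisation of 1,1,3-trichloroacetone with CF3CH2ONa in CF3CH2OH (0 → 25 °C), a strongly ionising, weakly nucleophilic medium in which the 1,3-dichloro-oxyallyl cation lives longer. Cycloaddition should give 2,4-dichloro-8,8-dimethylbicyclo[3.2.1]oct-6-en-3-one F1. Reductive dechlorination with Zn–Cu couple, NH4Cl and MeOH then gives 7.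

Step 6. Ozone may begin to attack the enol triflate double bond before the bridge alkene is fully consumed, or the bridge may be cleaved incompletely if ozone is under-dosed. The fallback sets out from 8 and returns at 13; it cleaves the bridge while no second alkene is present.
- Ozonolysis of 8 with NaBH4 work-up, which also reduces the ketone, gives cis-3,5-bis(hydroxymethyl)-2,4,4-trimethylcyclohexan-1-ol F2.
- Both primary hydroxyls are silylated (t-BuMe2SiCl, imidazole) to the bis(silyl ether) F3.
- Swern oxidation of the remaining secondary alcohol gives the ketone F4.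
- Me3SiI/HN(SiMe3)2 gives the thermodynamic trimethylsilyl enol ether F5, and CsF/PhNTf2 converts it into the enol triflate F6.
- Pd(OAc)2/PPh3/HCO2H/Et3N reduction gives the bis(silyl ether) of the ene-diol F7.
- Bu4NF removes both silyl groups to give 13.

Step 26. The hindered sulfonyl carbanion may add slowly to the weakly electrophilic polyenal, giving poor E/Z control and allowing decay of the anion. The fallback sets out from 24 and 39 and returns at 40; it reverses the polarity of the C7=C8 olefination.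
- 24 is oxidised with PhI(OAc)2 and catalytic TEMPO (neutral, to avoid epimerisation at C6 and double-bond migration) to cis-5-{(E)-4-[(tert-butyldiphenylsilyl)oxy]-3-methylbut-2-en-1-yl}-2,6,6-trimethylcyclohex-2-ene-1-carbaldehyde F8.
- 39 is reduced with NaBH4 (THF/MeOH, 0 °C) to the polyenyl alcohol F9.
- F9 is converted with PPh3·HBr (CH2Cl2, 0 °C) into the polyenyl triphenylphosphonium bromide F10.
- Wittig reaction of the ylide from F10 (NaOMe, CH2Cl2/MeOH, 0 °C) with F8, followed by thermal Z → E equilibration in heptane, gives 40.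

Further compounds
F1 | step 3 | 2,4-dichloro-8,8-dimethylbicyclo[3.2.1]oct-6-en-3-one (C–Cl epimers) | O=C1C(Cl)[C@H]2C=C[C@@H](C1Cl)C2(C)C
F2 | step 6 | cis-3,5-bis(hydroxymethyl)-2,4,4-trimethylcyclohexan-1-ol (carbinol epimers) | OC[C@@H]1[C@H](C)C(O)C[C@H](CO)C1(C)C
F3 | step 6 | cis-3,5-bis({[tert-butyl(dimethyl)silyl]oxy}methyl)-2,4,4-trimethylcyclohexan-1-ol | CC(C)(C)[Si](C)(C)OC[C@@H]1[C@H](C)C(O)C[C@H](CO[Si](C)(C)C(C)(C)C)C1(C)C
F4 | step 6 | cis-3,5-bis({[tert-butyl(dimethyl)silyl]oxy}methyl)-2,4,4-trimethylcyclohexan-1-one | CC(C)(C)[Si](C)(C)OC[C@@H]1[C@H](C)C(=O)C[C@H](CO[Si](C)(C)C(C)(C)C)C1(C)C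
F5 | step 6 | trimethylsilyl enol ether of F4 (double bond toward the methyl-bearing carbon) | CC(C)(C)[Si](C)(C)OC[C@@H]1C(C)=C(O[Si](C)(C)C)C[C@H](CO[Si](C)(C)C(C)(C)C)C1(C)C
F6 | step 6 | cis-3,5-bis({[tert-butyl(dimethyl)silyl]oxy}methyl)-2,4,4-trimethylcyclohex-1-en-1-yl trifluoromethanesulfonate | CC(C)(C)[Si](C)(C)OC[C@@H]1C(C)=C(OS(=O)(=O)C(F)(F)F)C[C@H](CO[Si](C)(C)C(C)(C)C)C1(C)C
F7 | step 6 | bis(tert-butyldimethylsilyl) ether of 13 | CC(C)(C)[Si](C)(C)OC[C@@H]1C(C)=CC[C@H](CO[Si](C)(C)C(C)(C)C)C1(C)C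
F8 | step 26 | cis-5-{(E)-4-[(tert-butyldiphenylsilyl)oxy]-3-methylbut-2-en-1-yl}-2,6,6-trimethylcyclohex-2-ene-1-carbaldehyde | O=C[C@@H]1C(C)=CC[C@H](C/C=C(\C)CO[Si](c2ccccc2)(c2ccccc2)C(C)(C)C)C1(C)C
F9 | step 26 | (2'S,all-E)-2'-(3-methylbut-2-enyl)-1'-(triethylsilyloxy)-3',4'-didehydro-1',2'-dihydro-8-apo-ψ-caroten-8-ol | CC(C)=CC[C@@H](/C=C/C(C)=C/C=C/C(C)=C/C=C/C(C)=C/C=C/C=C(C)/C=C/C=C(C)/CO)C(C)(C)O[Si](CC)(CC)CC
F10 | step 26 | triphenylphosphonium bromide from F9 (phosphorus on C8) | CC(C)=CC[C@@H](/C=C/C(C)=C/C=C/C(C)=C/C=C/C(C)=C/C=C/C=C(C)/C=C/C=C(C)/C[P+](c1ccccc1)(c1ccccc1)c1ccccc1)C(C)(C)O[Si](CC)(CC)CC.[Br-]
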